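**Strategy.** The route rests on cutting the C4–C4a bond of the pyranone ring C. Ring A carries an iodine on C4a, the carbon lying between methoxy-bearing C5 and C8a (the carbon that holds the ring oxygen O1). Exchange of this iodine for magnesium gives an aryl metal that acylates the ester group held on the same side of a tetrasubstituted acrylate double bond as the aryl ether oxygen. One operation closes ring C as a chromone, with the C3 oxygen already present and no regiochemical choice on the unsymmetrical A ring. The precursor is a methyl 3-aryl-3-(2-iodoaryloxy)-2-(methoxymethoxy)acrylate, assembled from a B-ring β-keto ester enol tosylate and a regiodefined iodophenol.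

Key step: step 13

Remarks on the chemistry:
- The acrylate geometry needed for closure (aryloxy and ester on the same side) is E by the CIP rules, because on C2 the acetal oxygen outranks the ester carbon.
- Compounds 3–5 and 22 are mixtures at a centre that is destroyed later in the same or a following step.
- The iodine is placed by directed lithiation at the aldehyde stage, not by electrophilic iodination of the phenol, so that its position does not depend on a steric bias.

**Step 1**
Reactants: 1 5-hydroxy-3,4-dimethoxybenzaldehyde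
Product: 2 3,4-dimethoxy-5-(triisopropylsilyloxy)benzaldehyde
Conditions: TIPSCl, imidazole, DMF, rt
Reagents that add atoms: triisopropylsilyl chloride, CC(C)[Si](Cl)(C(C)C)C(C)C
Why: Imidazole-promoted silylation of the phenol gives a bulky, non-coordinating aryl silyl ether that tolerates organolithium and Grignard reagents and shields the neighbouring ring position.

**Step 2**
Reactants: 2 3,4-dimethoxy-5-(triisopropylsilyloxy)benzaldehyde
Product: 6 2-iodo-3,4-dimethoxy-5-(triisopropylsilyloxy)benzaldehyde, via lithium α-amino alkoxide 3 (not isolated), via C2-aryllithium 4 (not isolated), via iodinated α-amino alkoxide 5 (not isolated)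
Conditions: Me2NCH2CH2N(Me)Li (from the amine and n-BuLi), THF, −20 °C; n-BuLi (3 equiv), −20 °C; I2, −78 °C → rt; H2O, aq Na2S2O3
Reagents that add atoms: iodine, II
Why: Directed ortho-lithiation through an in situ α-amino alkoxide masks the aldehyde and, together with the C3 methoxy group, should direct lithiation to C2, whereas C6 next to the bulky silyl ether should stay untouched; iodinolysis and aqueous work-up return the aldehyde.

**Step 3**
Reactants: 6 2-iodo-3,4-dimethoxy-5-(triisopropylsilyloxy)benzaldehyde
Product: 8 2-iodo-3,4-dimethoxy-5-(triisopropylsilyloxy)phenol, via aryl formate 7 (not isolated)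
Conditions: mCPBA, CH2Cl2, 0 °C → rt; then Et3N (cat.), MeOH, rt
Reagents that add atoms: mCPBA, O=C(OO)c1cccc(Cl)c1
Why: Baeyer–Villiger (Dakin-type) oxidation, in which the electron-rich aryl group with a para methoxy substituent migrates to oxygen, followed by mild methanolysis of the formate that should spare the aryl silyl ether.

**Step 4**
Reactants: 9 5-bromo-2-methoxyphenylacetic acid
Product: 11 2-(5-bromo-2-methoxyphenyl)-N-methoxy-N-methylacetamide, via acyl imidazolide 10 (not isolated)
Conditions: CDI, THF, rt; then MeNHOMe·HCl, rt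
Reagents that add atoms: N,O-dimethylhydroxylamine hydrochloride, CNOC.Cl
Why: Amide formation through the acyl imidazolide gives the Weinreb amide under neutral conditions.

**Step 5**
Reactants: 11 2-(5-bromo-2-methoxyphenyl)-N-methoxy-N-methylacetamide; 12 isopropenylmagnesium bromide
Product: 13 1-(5-bromo-2-methoxyphenyl)-3-methylbut-3-en-2-one
Conditions: THF, −20 → 0 °C; inverse quench into cold 1 M HCl
Reagents that add atoms: none
Why: Weinreb ketone synthesis, in which the chelated tetrahedral magnesium adduct prevents double addition and the acidic inverse quench keeps the liberated amine from adding to the new enone.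

**Step 6**
Reactants: 13 1-(5-bromo-2-methoxyphenyl)-3-methylbut-3-en-2-one
Product: 14 (2R)-1-(5-bromo-2-methoxyphenyl)-3-methylbut-3-en-2-ol
Conditions: (S)-Me-CBS (0.2 equiv), catecholborane, toluene, −78 °C; MeOH, then aq NaOH wash
Reagents that add atoms: none
Why: CBS reduction in which the α-branched sp2 isopropenyl group should act as the large substituent and the arylmethyl group as the small one, so the (S)-oxazaborolidine should deliver hydride to the face giving the (R)-carbinol (the sense of acetophenone to (R)-1-phenylethanol), while catecholborane at low temperature should leave the alkene alone.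

**Step 7**
Reactants: 14 (2R)-1-(5-bromo-2-methoxyphenyl)-3-methylbut-3-en-2-ol
Product: 15 tert-butyl{[(2R)-1-(5-bromo-2-methoxyphenyl)-3-methylbut-3-en-2-yl]oxy}dimethylsilane
Conditions: TBSCl, imidazole, DMF, rt
Reagents that add atoms: tert-butyldimethylsilyl chloride, CC(C)(C)[Si](C)(C)Cl
Why: Standard silyl ether formation protects the allylic alcohol for the organometallic and basic steps that follow, without touching the stereocentre.

**Step 8**
Reactants: 15 tert-butyl{[(2R)-1-(5-bromo-2-methoxyphenyl)-3-methylbut-3-en-2-yl]oxy}dimethylsilane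
Product: 17 3-[(2R)-2-(tert-butyldimethylsilyloxy)-3-methylbut-3-en-1-yl]-4-methoxybenzoic acid, via aryllithium 16 (not isolated)
Conditions: n-BuLi, THF, −78 °C; CO2; 1 M HCl to pH 3, 0 °C
Reagents that add atoms: carbon dioxide, O=C=O
Why: Bromine–lithium exchange followed by carboxylation of the aryllithium is fast at −78 °C and compatible with the silyl ether, the alkene and the methoxy group.

**Step 9**
Reactants: 18 methyl glycolate
Product: 19 methyl 2-(methoxymethoxy)acetate
Conditions: MOMCl, iPr2NEt, CH2Cl2, 0 °C → rt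
Reagents that add atoms: chloromethyl methyl ether, COCCl
Why: O-Alkylation of the primary alcohol with the chloromethyl ether gives the acetal-protected glycolate that later supplies C3 and its oxygen.

**Step 10**
Reactants: 17 3-[(2R)-2-(tert-butyldimethylsilyloxy)-3-methylbut-3-en-1-yl]-4-methoxybenzoic acid; 19 methyl 2-(methoxymethoxy)acetate
Product: 22 methyl 3-{3-[(2R)-2-(tert-butyldimethylsilyloxy)-3-methylbut-3-en-1-yl]-4-methoxyphenyl}-2-(methoxymethoxy)-3-oxopropanoate (both epimers at C2), via acyl imidazolide 20 (not isolated), via lithium ester enolate 21 (not isolated)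
Conditions: 17, CDI, THF, rt; added to 19/LiHMDS (3.5 equiv each), THF, −78 → −30 °C; AcOH
Reagents that add atoms: none
Why: Crossed Claisen condensation run as acylation of the preformed lithium enolate by the acyl imidazolide, a stronger acyl donor than a methyl benzoate, with excess enolate to absorb the imidazole N–H and the acidic product.

**Step 11**
Reactants: 22 the β-keto ester
Product: 23 methyl (2E)-3-{3-[(2R)-2-(tert-butyldimethylsilyloxy)-3-methylbut-3-en-1-yl]-4-methoxyphenyl}-2-(methoxymethoxy)-3-(tosyloxy)prop-2-enoate (tosyloxy and ester on the same side)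
Conditions: TsCl, TMEDA, LiCl, MeCN, 0 °C → rt
Reagents that add atoms: p-toluenesulfonyl chloride, Cc1ccc(S(=O)(=O)Cl)cc1
Why: Enol tosylation under lithium chelation control, in which the six-membered lithium chelate of the β-keto ester enolate holds the enolate oxygen and the ester carbonyl cis, so sulfonylation should give the isomer with tosyloxy and ester on the same side.

**Step 12**
Reactants: 23 the enol tosylate; 8 2-iodo-3,4-dimethoxy-5-(triisopropylsilyloxy)phenol
Product: 24 methyl (2E)-3-{3-[(2R)-2-(tert-butyldimethylsilyloxy)-3-methylbut-3-en-1-yl]-4-methoxyphenyl}-3-[2-iodo-3,4-dimethoxy-5-(triisopropylsilyloxy)phenoxy]-2-(methoxymethoxy)prop-2-enoate (aryloxy and ester on the same side)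
Conditions: K2CO3 (anhydrous), DMF, rt → 40 °C
Reagents that add atoms: none
Why: Nucleophilic vinylic substitution by addition–elimination, in which the phenoxide adds to the β-carbon and the short-lived ester enolate should expel tosylate before rotating, so the geometry should be retained (to be confirmed by NOE before step 13).

**Step 13**
Reactants: 24 the iodoaryloxy acrylate
Product: 26 2-{3-[(2R)-2-(tert-butyldimethylsilyloxy)-3-methylbut-3-en-1-yl]-4-methoxyphenyl}-5,6-dimethoxy-3-(methoxymethoxy)-7-(triisopropylsilyloxy)-4H-chromen-4-one, via arylmagnesium chloride 25 (not isolated)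
Conditions: iPrMgCl·LiCl (1.2 equiv), THF, −30 °C → rt; aq NH4Cl
Reagents that add atoms: none
Why: Iodine–magnesium exchange at C4a, an iodide activated by its two flanking oxygen substituents, should give arylmagnesium 25, whose carbanion attacks the ester carbonyl on the same side of the alkene and expels methoxide from the tetrahedral magnesium alkoxide. The closest known reaction type is the Parham cyclization (halogen–metal exchange then intramolecular acylation), here in the form that turns a β-aryloxyacrylate into a chromone. Ring C (O1–C2–C3–C4–C4a–C8a) closes in the 6-exo-trig mode by formation of C4–C4a. No stereocentre is formed, and the remote, silyl-protected (R)-carbinol is not touched. The step needs exchange to outrun addition of the Grignard reagent to the ester, which the iodide, the low temperature and the deactivated push–pull ester should secure, and it needs the E geometry set in steps 11 and 12 so that the ester is within reach. The position of the iodine alone decides where the ring closes, and the chromone formed is a vinylogous ester that should resist a second addition.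

**Step 14**
Reactants: 26 the fully protected flavonol
Product: 27 7-hydroxy-2-{3-[(2R)-2-hydroxy-3-methylbut-3-en-1-yl]-4-methoxyphenyl}-5,6-dimethoxy-3-(methoxymethoxy)-4H-chromen-4-one
Conditions: TBAF (3 equiv), THF, 0 °C → rt; aq NH4Cl
Reagents that add atoms: none
Why: Fluoride cleaves both the aryl triisopropylsilyl ether and the secondary tert-butyldimethylsilyl ether, while the acetal, the methyl ethers and the alkene are inert.

**Step 15**
Reactants: 27 the 3-O-methoxymethyl flavonol
Product: 28 3,7-dihydroxy-2-{3-[(2R)-2-hydroxy-3-methylbut-3-en-1-yl]-4-methoxyphenyl}-5,6-dimethoxy-4H-chromen-4-one (target)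
Conditions: HCl (1 M in MeOH), THF, rt → 40 °C
Reagents that add atoms: none
Why: Acid-catalysed methanolysis of the methoxymethyl acetal of the acidic 3-hydroxyl is easy under conditions too mild to ionise the secondary allylic alcohol or cleave the methyl ethers.

**Compound list**

1 | 5-hydroxy-3,4-dimethoxybenzaldehyde | COc1cc(C=O)cc(O)c1OC | starting material
2 | 3,4-dimethoxy-5-(triisopropylsilyloxy)benzaldehyde | COc1cc(C=O)cc(O[Si](C(C)C)(C(C)C)C(C)C)c1OC | intermediate
3 | lithium α-amino alkoxide from 2 and lithium N,N,N'-trimethylethylenediamide (racemic at the new carbon) | [Li]OC(N(C)CCN(C)C)c1cc(OC)c(OC)c(O[Si](C(C)C)(C(C)C)C(C)C)c1 | intermediate (not isolated)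
4 | C2-lithiated α-amino alkoxide (lithium between the alkoxide-bearing carbon and the C3 methoxy group) | [Li]OC(N(C)CCN(C)C)c1cc(O[Si](C(C)C)(C(C)C)C(C)C)c(OC)c(OC)c1[Li] | intermediate (not isolated)
5 | C2-iodinated α-amino alkoxide | [Li]OC(N(C)CCN(C)C)c1cc(O[Si](C(C)C)(C(C)C)C(C)C)c(OC)c(OC)c1I | intermediate (not isolated)
6 | 2-iodo-3,4-dimethoxy-5-(triisopropylsilyloxy)benzaldehyde | O=Cc1cc(O[Si](C(C)C)(C(C)C)C(C)C)c(OC)c(OC)c1I | intermediate
7 | 2-iodo-3,4-dimethoxy-5-(triisopropylsilyloxy)phenyl formate | O=COc1cc(O[Si](C(C)C)(C(C)C)C(C)C)c(OC)c(OC)c1I | intermediate (not isolated)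
8 | 2-iodo-3,4-dimethoxy-5-(triisopropylsilyloxy)phenol | Oc1cc(O[Si](C(C)C)(C(C)C)C(C)C)c(OC)c(OC)c1I | intermediate
9 | 5-bromo-2-methoxyphenylacetic acid | COc1ccc(Br)cc1CC(=O)O | starting material
10 | 2-(5-bromo-2-methoxyphenyl)-1-(1H-imidazol-1-yl)ethan-1-one | COc1ccc(Br)cc1CC(=O)n1ccnc1 | intermediate (not isolated)
11 | 2-(5-bromo-2-methoxyphenyl)-N-methoxy-N-methylacetamide | COc1ccc(Br)cc1CC(=O)N(C)OC | intermediate
12 | isopropenylmagnesium bromide | C=C(C)[Mg]Br | starting material
13 | 1-(5-bromo-2-methoxyphenyl)-3-methylbut-3-en-2-one | C=C(C)C(=O)Cc1cc(Br)ccc1OC | intermediate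
14 | (2R)-1-(5-bromo-2-methoxyphenyl)-3-methylbut-3-en-2-ol | C=C(C)[C@H](O)Cc1cc(Br)ccc1OC | intermediate
15 | tert-butyl{[(2R)-1-(5-bromo-2-methoxyphenyl)-3-methylbut-3-en-2-yl]oxy}dimethylsilane | C=C(C)[C@H](O[Si](C)(C)C(C)(C)C)Cc1cc(Br)ccc1OC | intermediate
16 | aryllithium from 15 (lithium in place of bromine) | C=C(C)[C@H](O[Si](C)(C)C(C)(C)C)Cc1cc([Li])ccc1OC | intermediate (not isolated)
17 | 3-[(2R)-2-(tert-butyldimethylsilyloxy)-3-methylbut-3-en-1-yl]-4-methoxybenzoic acid | C=C(C)[C@H](O[Si](C)(C)C(C)(C)C)Cc1cc(C(=O)O)ccc1OC | intermediate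
18 | methyl glycolate | COC(=O)CO | starting material
19 | methyl 2-(methoxymethoxy)acetate | COCOCC(=O)OC | intermediate
20 | acyl imidazolide of 17 | C=C(C)[C@H](O[Si](C)(C)C(C)(C)C)Cc1cc(C(=O)n2ccnc2)ccc1OC | intermediate (not isolated)
21 | lithium enolate of 19 | [Li]OC(OC)=COCOC | intermediate (not isolated)
22 | methyl 3-{3-[(2R)-2-(tert-butyldimethylsilyloxy)-3-methylbut-3-en-1-yl]-4-methoxyphenyl}-2-(methoxymethoxy)-3-oxopropanoate (both C2 epimers) | C=C(C)[C@H](O[Si](C)(C)C(C)(C)C)Cc1cc(C(=O)C(OCOC)C(=O)OC)ccc1OC | intermediate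
23 | methyl (2E)-3-{3-[(2R)-2-(tert-butyldimethylsilyloxy)-3-methylbut-3-en-1-yl]-4-methoxyphenyl}-2-(methoxymethoxy)-3-(tosyloxy)prop-2-enoate | C=C(C)[C@H](O[Si](C)(C)C(C)(C)C)Cc1cc(/C(OS(=O)(=O)c2ccc(C)cc2)=C(\OCOC)C(=O)OC)ccc1OC | intermediate
24 | methyl (2E)-3-{3-[(2R)-2-(tert-butyldimethylsilyloxy)-3-methylbut-3-en-1-yl]-4-methoxyphenyl}-3-[2-iodo-3,4-dimethoxy-5-(triisopropylsilyloxy)phenoxy]-2-(methoxymethoxy)prop-2-enoate | C=C(C)[C@H](O[Si](C)(C)C(C)(C)C)Cc1cc(/C(Oc2cc(O[Si](C(C)C)(C(C)C)C(C)C)c(OC)c(OC)c2I)=C(\OCOC)C(=O)OC)ccc1OC | intermediate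
25 | arylmagnesium chloride from 24 (MgCl in place of iodine at C4a) | C=C(C)[C@H](O[Si](C)(C)C(C)(C)C)Cc1cc(/C(Oc2cc(O[Si](C(C)C)(C(C)C)C(C)C)c(OC)c(OC)c2[Mg]Cl)=C(\OCOC)C(=O)OC)ccc1OC | intermediate (not isolated)
26 | 2-{3-[(2R)-2-(tert-butyldimethylsilyloxy)-3-methylbut-3-en-1-yl]-4-methoxyphenyl}-5,6-dimethoxy-3-(methoxymethoxy)-7-(triisopropylsilyloxy)-4H-chromen-4-one | C=C(C)[C@H](O[Si](C)(C)C(C)(C)C)Cc1cc(-c2oc3cc(O[Si](C(C)C)(C(C)C)C(C)C)c(OC)c(OC)c3c(=O)c2OCOC)ccc1OC | intermediate
27 | 7-hydroxy-2-{3-[(2R)-2-hydroxy-3-methylbut-3-en-1-yl]-4-methoxyphenyl}-5,6-dimethoxy-3-(methoxymethoxy)-4H-chromen-4-one | C=C(C)[C@H](O)Cc1cc(-c2oc3cc(O)c(OC)c(OC)c3c(=O)c2OCOC)ccc1OC | intermediate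
28 | 3,7-dihydroxy-2-{3-[(2R)-2-hydroxy-3-methylbut-3-en-1-yl]-4-methoxyphenyl}-5,6-dimethoxy-4H-chromen-4-one | C=C(C)[C@H](O)Cc1cc(-c2oc3cc(O)c(OC)c(OC)c3c(=O)c2O)ccc1OC | target

**Step count and risks**

Total step count: 15. Longest linear sequence: 11 steps (steps 4–8 and 10–15, from 9 to 28).

Steps most likely to fail:

1. Step 12. The phenoxide may attack sulfur and take over the sulfonyl group instead of adding to the hindered, fully substituted β-carbon. Prolonged exposure to phenoxide may also scramble the alkene geometry by reversible addition. The fallback sets out from 22 and returns at 24. 22 would be treated with Ph3PCl2 and Et3N in MeCN to give the vinylogous acid chloride methyl (2E)-3-aryl-3-chloro-2-(methoxymethoxy)prop-2-enoate F1, of which the isomer with chlorine and ester on the same side would be taken on. Its leaving group offers no second electrophilic atom, and substitution by 8 (K2CO3, cat. DABCO, DMF, rt) would give 24.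

2. Step 13. Exchange at the electron-rich iodide may be slower than attack of the Grignard reagent on the ester, or the aryl metal may be protonated before it reaches the deactivated ester. The fallback changes the internal electrophile to a Weinreb amide and the metal to lithium; it sets out from 19 and 20 and returns at 26. 19 would be converted (MeNHOMe·HCl, iPrMgCl, THF, −20 °C) into N-methoxy-N-methyl-2-(methoxymethoxy)acetamide F2. Its lithium enolate (LiHMDS, −78 °C) would be acylated by 20 to give the β-keto Weinreb amide F3. Tosylation as in step 11 would give the enol tosylate F4, and substitution with 8 as in step 12 would give the aryloxy acrylamide F5. Treatment of F5 with t-BuLi (2 equiv, THF, −95 °C) would bring about iodine–lithium exchange and addition to the amide; the chelated adduct collapses only on work-up, to 26.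

3. Step 6. Facial discrimination between the isopropenyl and arylmethyl groups may be insufficient, or the borane may add to the alkene. The fallback sets out from 13 and returns at 14. Luche reduction (NaBH4, CeCl3·7H2O, MeOH, 0 °C) would give the racemic alcohol F6. Sharpless kinetic resolution (Ti(OiPr)4, L-(+)-DIPT, t-BuOOH 0.6 equiv, 4 Å sieves, CH2Cl2, −20 °C) should epoxidise the (S)-enantiomer faster and leave (R)-alcohol 14 for chromatographic separation.

**Further compounds**

F1 | step 12 | methyl (2E)-3-{3-[(2R)-2-(tert-butyldimethylsilyloxy)-3-methylbut-3-en-1-yl]-4-methoxyphenyl}-3-chloro-2-(methoxymethoxy)prop-2-enoate | C=C(C)[C@H](O[Si](C)(C)C(C)(C)C)Cc1cc(/C(Cl)=C(\OCOC)C(=O)OC)ccc1OC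
F2 | step 13 | N-methoxy-N-methyl-2-(methoxymethoxy)acetamide | COCOCC(=O)N(C)OC
F3 | step 13 | 3-{3-[(2R)-2-(tert-butyldimethylsilyloxy)-3-methylbut-3-en-1-yl]-4-methoxyphenyl}-N-methoxy-2-(methoxymethoxy)-N-methyl-3-oxopropanamide | C=C(C)[C@H](O[Si](C)(C)C(C)(C)C)Cc1cc(C(=O)C(OCOC)C(=O)N(C)OC)ccc1OC
F4 | step 13 | (2E)-3-{3-[(2R)-2-(tert-butyldimethylsilyloxy)-3-methylbut-3-en-1-yl]-4-methoxyphenyl}-N-methoxy-2-(methoxymethoxy)-N-methyl-3-(tosyloxy)prop-2-enamide | C=C(C)[C@H](O[Si](C)(C)C(C)(C)C)Cc1cc(/C(OS(=O)(=O)c2ccc(C)cc2)=C(\OCOC)C(=O)N(C)OC)ccc1OC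
F5 | step 13 | (2E)-3-{3-[(2R)-2-(tert-butyldimethylsilyloxy)-3-methylbut-3-en-1-yl]-4-methoxyphenyl}-3-[2-iodo-3,4-dimethoxy-5-(triisopropylsilyloxy)phenoxy]-N-methoxy-2-(methoxymethoxy)-N-methylprop-2-enamide | C=C(C)[C@H](O[Si](C)(C)C(C)(C)C)Cc1cc(/C(Oc2cc(O[Si](C(C)C)(C(C)C)C(C)C)c(OC)c(OC)c2I)=C(\OCOC)C(=O)N(C)OC)ccc1OC
F6 | step 6 | racemic 1-(5-bromo-2-methoxyphenyl)-3-methylbut-3-en-2-ol | C=C(C)C(O)Cc1cc(Br)ccc1OC
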